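**Strategy.** Everything rests on cutting the bond between the styryl CH and the quaternary ring carbon C1 of the cyclohexene. C1 is flanked by the aryl-bearing methine C6, and the ortho oxygen of that aryl ring (the later O1 of the second coumarin) serves as anchor for the styryl unit, bound as an alkenyl sulfonate. Photoredox decarboxylation at C1 gives a tertiary radical that captures the tethered alkenyl group at its sulfonyl-bearing carbon and expels SO2; in one operation the C–C bond and the quaternary centre form, styryl cis to aryl. The precursor is a sulfonate-linked cyclohexenecarboxylic acid made by an enantioselective Diels–Alder reaction; the second coumarin is closed last.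

Key step: step 8

Assumption 1: electrophilic iodination of 5,7-dimethoxycoumarin takes place at C8, the position between O1 and the 7-methoxy group.
Assumption 2: the (S)-oxazaborolidinium catalyst of step 5 is written for endo addition to the Cα-re face of methacrolein; if the exo mode dominates, the (R)-catalyst is used and the C1-epimeric adduct is carried on, since step 8 erases that carbon.

Step 1
Reactants: 1 5,7-dimethoxycoumarin
Product: 2 8-iodo-5,7-dimethoxycoumarin
Conditions: NIS, TFA (cat.), MeCN, rt
Reagents that add atoms: N-iodosuccinimide, O=C1CCC(=O)N1I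
Why: Electrophilic aromatic iodination should take place at C8, which is activated by O1, the 7-methoxy group (both ortho) and the 5-methoxy group (para) and is less hindered than C6.

Step 2
Reactants: 2 8-iodo-5,7-dimethoxycoumarin; 3 ethenesulfonyl fluoride
Product: 4 (E)-2-(5,7-dimethoxy-2-oxo-2H-chromen-8-yl)ethene-1-sulfonyl fluoride
Conditions: Pd(OAc)2 (5 mol%), AgO2CCF3, acetone, 60 °C
Reagents that add atoms: none
Why: Silver-promoted Heck–Mizoroki coupling of an aryl iodide with ethenesulfonyl fluoride should give the E alkene by syn insertion and syn β-hydride elimination, the S–F bond being inert to Pd.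

Step 3
Reactants: 5 2-hydroxy-4,6-dimethoxybenzaldehyde
Product: 6 2-(tert-butyldimethylsilyloxy)-4,6-dimethoxybenzaldehyde
Conditions: TBSCl, imidazole, DMF, rt
Reagents that add atoms: tert-butyldimethylsilyl chloride, C[Si](C)(Cl)C(C)(C)C
Why: Standard silylation of the phenol masks it for steps 4 and 5 and at the same time prepares it as the silyl ether needed for the later Si–F exchange.

Step 4
Reactants: 6 2-(tert-butyldimethylsilyloxy)-4,6-dimethoxybenzaldehyde; 7 diethyl (2-methylallyl)phosphonate
Product: 8 (E)-tert-butyl[3,5-dimethoxy-2-(3-methylbuta-1,3-dien-1-yl)phenoxy]dimethylsilane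
Conditions: LDA, THF, −78 °C to rt
Reagents that add atoms: none
Why: Horner–Wadsworth–Emmons olefination with the α-anion of an allylic phosphonate should give the conjugated diene with the E geometry typical of aryl aldehydes.

Step 5
Reactants: 8 (E)-tert-butyl[3,5-dimethoxy-2-(3-methylbuta-1,3-dien-1-yl)phenoxy]dimethylsilane; 9 methacrolein
Product: 10 (1S,2S)-2-[2-(tert-butyldimethylsilyloxy)-4,6-dimethoxyphenyl]-1,4-dimethylcyclohex-3-ene-1-carbaldehyde (formyl cis to aryl)
Conditions: (S)-B-o-tolyl-CBS-oxazaborolidine·Tf2NH (20 mol%), CH2Cl2, −78 to −40 °C; exo diastereomer removed by chromatography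
Reagents that add atoms: none
Why: Catalytic enantioselective Diels–Alder reaction in which the 1-aryl and 3-methyl groups of the diene both direct the formyl-bearing carbon next to the aryl-bearing carbon, the oxazaborolidinium-bound s-trans enal is attacked on one face so that the aryl-bearing stereocentre is set by the catalyst, and the endo mode places formyl cis to aryl; the exo adduct is removed because it carries the opposite configuration at the aryl-bearing carbon.

Step 6
Reactants: 10 (1S,2S)-2-[2-(tert-butyldimethylsilyloxy)-4,6-dimethoxyphenyl]-1,4-dimethylcyclohex-3-ene-1-carbaldehyde; 4 (E)-2-(5,7-dimethoxy-2-oxo-2H-chromen-8-yl)ethene-1-sulfonyl fluoride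
Product: 11 2-[(1S,6S)-6-formyl-3,6-dimethylcyclohex-2-en-1-yl]-3,5-dimethoxyphenyl (E)-2-(5,7-dimethoxy-2-oxo-2H-chromen-8-yl)ethene-1-sulfonate
Conditions: DBU (20 mol%), MeCN, rt to 50 °C
Reagents that add atoms: none
Why: Sulfur(VI) fluoride exchange between an aryl silyl ether and a sulfonyl fluoride, driven by Si–F bond formation, should join the two halves as the aryl alkenesulfonate without touching the non-enolisable aldehyde or the lactone.

Step 7
Reactants: 11 2-[(1S,6S)-6-formyl-3,6-dimethylcyclohex-2-en-1-yl]-3,5-dimethoxyphenyl (E)-2-(5,7-dimethoxy-2-oxo-2H-chromen-8-yl)ethene-1-sulfonate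
Product: 12 (1S,2S)-2-[2-({[(E)-2-(5,7-dimethoxy-2-oxo-2H-chromen-8-yl)ethenyl]sulfonyl}oxy)-4,6-dimethoxyphenyl]-1,4-dimethylcyclohex-3-ene-1-carboxylic acid
Conditions: NaClO2, NaH2PO4, 2-methyl-2-butene, t-BuOH/H2O, 0 °C to rt
Reagents that add atoms: sodium chlorite, [Na+].[O-]Cl=O
Why: Pinnick oxidation converts the hindered aldehyde into the acid under mild buffered conditions, with the alkene scavenger protecting the electron-rich rings and C=C bonds from hypochlorite.

Step 8
Reactants: 12 (1S,2S)-2-[2-({[(E)-2-(5,7-dimethoxy-2-oxo-2H-chromen-8-yl)ethenyl]sulfonyl}oxy)-4,6-dimethoxyphenyl]-1,4-dimethylcyclohex-3-ene-1-carboxylic acid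
Product: 13 8-{(E)-2-[(1R,2R)-2-(2-hydroxy-4,6-dimethoxyphenyl)-1,4-dimethylcyclohex-3-en-1-yl]ethenyl}-5,7-dimethoxy-2H-chromen-2-one
Conditions: Ir[dF(CF3)ppy]2(dtbbpy)PF6 (2 mol%), K2HPO4, degassed DMF (0.005 M), blue LEDs, rt; aq. NH4Cl work-up
Reagents that add atoms: none
Why: Proposed new method: the excited Ir(III) catalyst oxidises the carboxylate of 12, loss of CO2 gives the tertiary C1 radical, this adds to the sulfonyl-bearing carbon of the tethered alkenyl sulfonate to give a benzylic radical, and β-scission expels ArOSO2•, which is reduced by Ir(II) and loses SO2 to leave the phenol, so that the styryl group migrates from sulfur to carbon; the closest known reactions are the intermolecular photoredox decarboxylative alkenylation of acids with styryl sulfones and radical Smiles-type ipso migrations from sulfonates with SO2 extrusion. The only ring closed is a transient seven-membered benzo-fused cyclic sulfonate (7-exo-trig attack) that is opened again by the β-scission, so no new ring remains in 13. The quaternary stereocentre is controlled by the tether: the acceptor hangs through O–SO2 on the ortho carbon of the aryl group at the neighbouring stereocentre, so only the radical face syn to that aryl is within reach and styryl should end up cis to aryl, whatever the configuration of the carboxyl-bearing carbon in 12. The step needs attack at the α-sulfonyl carbon (secured by benzylic stabilisation of the adduct radical), intramolecular capture over intermolecular capture (high dilution) and E geometry (β-scission to the conjugated trans alkene, the Z isomer being strongly hindered by the quaternary carbon).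

Step 9
Reactants: 13 8-{(E)-2-[(1R,2R)-2-(2-hydroxy-4,6-dimethoxyphenyl)-1,4-dimethylcyclohex-3-en-1-yl]ethenyl}-5,7-dimethoxy-2H-chromen-2-one
Product: 14 3-{(1R,6R)-6-[(E)-2-(5,7-dimethoxy-2-oxo-2H-chromen-8-yl)ethenyl]-3,6-dimethylcyclohex-2-en-1-yl}-2-hydroxy-4,6-dimethoxybenzaldehyde
Conditions: MgCl2, Et3N, (CH2O)n, MeCN, reflux
Reagents that add atoms: paraformaldehyde (as formaldehyde), C=O
Why: Magnesium-phenoxide-directed ortho-formylation (Casnati–Skattebøl) should deliver the formyl group to the only free position ortho to the phenol, a second formaldehyde oxidising the intermediate benzylic alkoxide.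

Step 10
Reactants: 14 3-{(1R,6R)-6-[(E)-2-(5,7-dimethoxy-2-oxo-2H-chromen-8-yl)ethenyl]-3,6-dimethylcyclohex-2-en-1-yl}-2-hydroxy-4,6-dimethoxybenzaldehyde
Product: 16 8-{(E)-2-[(1R,2R)-2-(5,7-dimethoxy-2-oxo-2H-chromen-8-yl)-1,4-dimethylcyclohex-3-en-1-yl]ethenyl}-5,7-dimethoxy-2H-chromen-2-one (CNP0164660.2), via phosphorane ester 15 (not isolated)
Conditions: Ph3P=C=C=O, toluene, reflux
Reagents that add atoms: (triphenylphosphoranylidene)ketene, O=C=C=P(c1ccccc1)(c1ccccc1)c1ccccc1
Why: Bestmann coumarin synthesis, in which the phenol adds to the ketenylidene ylide and the resulting ester phosphorane closes the pyranone by intramolecular Wittig reaction with the ortho aldehyde, leaving both stereocentres untouched.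

**Compound list**

1 | 5,7-dimethoxycoumarin | COc1cc(OC)c2ccc(=O)oc2c1 | starting material
2 | 8-iodo-5,7-dimethoxycoumarin | COc1cc(OC)c2ccc(=O)oc2c1I | intermediate
3 | ethenesulfonyl fluoride | C=CS(=O)(=O)F | starting material
4 | (E)-2-(5,7-dimethoxy-2-oxo-2H-chromen-8-yl)ethene-1-sulfonyl fluoride | COc1cc(OC)c2ccc(=O)oc2c1/C=C/S(=O)(=O)F | intermediate
5 | 2-hydroxy-4,6-dimethoxybenzaldehyde | COc1cc(O)c(C=O)c(OC)c1 | starting material
6 | 2-(tert-butyldimethylsilyloxy)-4,6-dimethoxybenzaldehyde | COc1cc(O[Si](C)(C)C(C)(C)C)c(C=O)c(OC)c1 | intermediate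
7 | diethyl (2-methylallyl)phosphonate | CCOP(=O)(CC(C)=C)OCC | starting material
8 | (E)-tert-butyl[3,5-dimethoxy-2-(3-methylbuta-1,3-dien-1-yl)phenoxy]dimethylsilane | COc1cc(O[Si](C)(C)C(C)(C)C)c(/C=C/C(C)=C)c(OC)c1 | intermediate
9 | methacrolein | CC(=C)C=O | starting material
10 | (1S,2S)-2-[2-(tert-butyldimethylsilyloxy)-4,6-dimethoxyphenyl]-1,4-dimethylcyclohex-3-ene-1-carbaldehyde (formyl cis to aryl) | O=C[C@@]1(C)CCC(C)=C[C@H]1c1c(O[Si](C)(C)C(C)(C)C)cc(OC)cc1OC | intermediate
11 | 2-[(1S,6S)-6-formyl-3,6-dimethylcyclohex-2-en-1-yl]-3,5-dimethoxyphenyl (E)-2-(5,7-dimethoxy-2-oxo-2H-chromen-8-yl)ethene-1-sulfonate | O=C[C@@]1(C)CCC(C)=C[C@H]1c1c(OS(=O)(=O)/C=C/c2c(OC)cc(OC)c3ccc(=O)oc23)cc(OC)cc1OC | intermediate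
12 | (1S,2S)-2-[2-({[(E)-2-(5,7-dimethoxy-2-oxo-2H-chromen-8-yl)ethenyl]sulfonyl}oxy)-4,6-dimethoxyphenyl]-1,4-dimethylcyclohex-3-ene-1-carboxylic acid | OC(=O)[C@@]1(C)CCC(C)=C[C@H]1c1c(OS(=O)(=O)/C=C/c2c(OC)cc(OC)c3ccc(=O)oc23)cc(OC)cc1OC | intermediate
13 | 8-{(E)-2-[(1R,2R)-2-(2-hydroxy-4,6-dimethoxyphenyl)-1,4-dimethylcyclohex-3-en-1-yl]ethenyl}-5,7-dimethoxy-2H-chromen-2-one (styryl cis to aryl) | COc1cc(OC)c2ccc(=O)oc2c1/C=C/[C@@]1(C)CCC(C)=C[C@H]1c1c(O)cc(OC)cc1OC | intermediate
14 | 3-{(1R,6R)-6-[(E)-2-(5,7-dimethoxy-2-oxo-2H-chromen-8-yl)ethenyl]-3,6-dimethylcyclohex-2-en-1-yl}-2-hydroxy-4,6-dimethoxybenzaldehyde | COc1cc(OC)c2ccc(=O)oc2c1/C=C/[C@@]1(C)CCC(C)=C[C@H]1c1c(O)c(C=O)c(OC)cc1OC | intermediate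
15 | 2-formyl-3,5-dimethoxy-6-(cyclohexenyl as in 14)phenyl (triphenylphosphoranylidene)acetate | COc1cc(OC)c2ccc(=O)oc2c1/C=C/[C@@]1(C)CCC(C)=C[C@H]1c1c(OC(=O)C=P(c2ccccc2)(c2ccccc2)c2ccccc2)c(C=O)c(OC)cc1OC | intermediate
16 | 8-{(E)-2-[(1R,2R)-2-(5,7-dimethoxy-2-oxo-2H-chromen-8-yl)-1,4-dimethylcyclohex-3-en-1-yl]ethenyl}-5,7-dimethoxy-2H-chromen-2-one (CNP0164660.2) | COc1cc(OC)c2ccc(=O)oc2c1/C=C/[C@@]1(C)CCC(C)=C[C@H]1c1c(OC)cc(OC)c2ccc(=O)oc12 | target

**Step count.** Total: 10 steps. Longest linear sequence: 8 steps (5 to 16, steps 3 to 10).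

**Steps most likely to fail**

Step 8 (proposed new method). The seven-membered ipso capture may be too slow, so that the tertiary radical is quenched by hydrogen transfer or adds to a second molecule on the face anti to the aryl group. The excited catalyst may also be quenched by the electron-rich rings or the phenol being formed, and energy transfer may isomerise the new styrene to Z. The fallback uses known chemistry and sets out from aldehyde 10, whose formyl carbon already sits cis to the aryl group. Wittig methylenation (Ph3P=CH2, THF) should give the vinyl compound F1. Heck coupling of F1 with iodide 2 (Pd(OAc)2, P(o-tol)3, Et3N, DMF, 90 °C) should give the E-styryl silyl ether F2. Fluoride (TBAF, THF) then cleaves the silyl ether and returns to the route at 13. This fallback takes the configuration of the quaternary carbon from the endo selectivity of step 5 and builds the styryl unit at the aryl–vinyl bond instead.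

Step 5. The strongly acidic catalyst may oligomerise the electron-rich diene, and facial or endo/exo control may be insufficient with the twisted, doubly ortho-substituted aryl diene. The fallback sets out from diene 8 and uses a two-point-binding dienophile. A Cu(II)–bis(oxazoline)-catalysed Diels–Alder reaction with 3-acryloyloxazolidin-2-one ([Cu(t-Bu-box)](SbF6)2, CH2Cl2, ligand antipode chosen for the drawn configuration) should give the cis imide F3. Enolate methylation (NaHMDS, MeI, −78 °C, methyl entering anti to the aryl group) should give the quaternary imide F4. LiBH4 reduction should give the primary alcohol F5, and Dess–Martin oxidation returns to the route at 10.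

Step 1. Iodination may leak to C6 or C3, and the following Heck reaction at the doubly ortho-substituted position may stall. The fallback sets out from salicylaldehyde 5 and fixes the substitution pattern by symmetry. A second magnesium-mediated ortho-formylation (MgCl2, Et3N, paraformaldehyde) should give the symmetric dialdehyde F6. One equivalent of (triphenylphosphoranylidene)ketene closes the coumarin on either formyl group and should give the same 8-formylcoumarin F7. Olefination of F7 with methanedisulfonyl fluoride (Et3N, MeCN) returns to the route at 4.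

Further compounds
F1 | step 8 | tert-butyl{2-[(1R,6R)-6-ethenyl-3,6-dimethylcyclohex-2-en-1-yl]-3,5-dimethoxyphenoxy}dimethylsilane (vinyl cis to aryl) | C=C[C@@]1(C)CCC(C)=C[C@H]1c1c(O[Si](C)(C)C(C)(C)C)cc(OC)cc1OC
F2 | step 8 | tert-butyldimethylsilyl ether of 13 | COc1cc(OC)c2ccc(=O)oc2c1/C=C/[C@@]1(C)CCC(C)=C[C@H]1c1c(O[Si](C)(C)C(C)(C)C)cc(OC)cc1OC
F3 | step 5 | 3-{[(1S,2R)-2-[2-(tert-butyldimethylsilyloxy)-4,6-dimethoxyphenyl]-4-methylcyclohex-3-en-1-yl]carbonyl}oxazolidin-2-one (acyl cis to aryl) | O=C(N1CCOC1=O)[C@H]1CCC(C)=C[C@H]1c1c(O[Si](C)(C)C(C)(C)C)cc(OC)cc1OC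
F4 | step 5 | 3-{[(1S,2S)-2-[2-(tert-butyldimethylsilyloxy)-4,6-dimethoxyphenyl]-1,4-dimethylcyclohex-3-en-1-yl]carbonyl}oxazolidin-2-one (acyl cis to aryl) | O=C(N1CCOC1=O)[C@@]1(C)CCC(C)=C[C@H]1c1c(O[Si](C)(C)C(C)(C)C)cc(OC)cc1OC
F5 | step 5 | [(1S,2R)-2-[2-(tert-butyldimethylsilyloxy)-4,6-dimethoxyphenyl]-1,4-dimethylcyclohex-3-en-1-yl]methanol (hydroxymethyl cis to aryl) | OC[C@@]1(C)CCC(C)=C[C@H]1c1c(O[Si](C)(C)C(C)(C)C)cc(OC)cc1OC
F6 | step 1 | 2-hydroxy-4,6-dimethoxybenzene-1,3-dicarbaldehyde | COc1cc(OC)c(C=O)c(O)c1C=O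
F7 | step 1 | 5,7-dimethoxy-2-oxo-2H-chromene-8-carbaldehyde | COc1cc(OC)c2ccc(=O)oc2c1C=O
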